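Everything rests on disconnecting the adjacent ring carbons C1 (quaternary: methyl and homofarnesyl chain) and C2 (CH with the hydroxypropyl arm) of the cyclohexane. Because they sit between C6 and C3, both held at carbonyl level, a 2-methylcyclohexenone (C6 ketone, C1=C2 alkene, C3 ketal) can take up a 3-silyloxypropyl nucleophile at C2 under chiral copper catalysis and an allyl group at C1 through the resulting enolate. One flask thus forms the C2–arm and C1–chain bonds and both stereocentres, trans, with no ring closure. The precursor, 7-methyl-1,4-dioxaspiro[4.5]dec-6-en-8-one, is made regiospecifically from the parent enone by α-iodination and methylation.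

Key step: step 4

Remark: ring atoms are numbered as in the target throughout (C1 quaternary, C2 arm-bearing CH, C3 alkylidene/carbonyl carbon, C4, C5, C6 carbinol).
Remark: the ligand antipode used in step 4 is the one that delivers the alkyl group to the Si face of the β-carbon of 3; both antipodes are commercial.
Remark: the arm is carried as a tert-butyldiphenylsilyl ether so that it survives the acidic ketal hydrolysis of step 6; the β-carbon of 3 is neopentyl-like (next to the ketal carbon), which is why the risk is placed in step 4.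

Step 1
Reactants: 1 1,4-dioxaspiro[4.5]dec-6-en-8-one
Product: 2 7-iodo-1,4-dioxaspiro[4.5]dec-6-en-8-one
Conditions: I2, pyridine, CH2Cl2, 0 °C → rt
Reagents that add atoms: iodine, II
Why: α-Iodination of the enone by the pyridine addition–iodination–elimination sequence (Baylis–Hillman-type mechanism) should place iodine only on the α-vinylic carbon, which fixes where the methyl group will sit.

Step 2
Reactants: 2 7-iodo-1,4-dioxaspiro[4.5]dec-6-en-8-one
Product: 3 7-methyl-1,4-dioxaspiro[4.5]dec-6-en-8-one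
Conditions: MeB(OH)2, Pd(dppf)Cl2 (cat.), K2CO3, dioxane/H2O, 80 °C
Reagents that add atoms: methylboronic acid, CB(O)O
Why: Suzuki–Miyaura coupling of the activated alkenyl iodide should exchange iodine for methyl without moving the double bond, so the 2-methylenone forms as one regioisomer.

Step 3
Reactants: 4 (3-bromopropoxy)(tert-butyl)diphenylsilane
Product: 5 [3-(tert-butyldiphenylsilyloxy)propyl]magnesium bromide
Conditions: Mg turnings, Et2O, reflux; used as solution
Reagents that add atoms: magnesium, [Mg]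
Why: Grignard formation by magnesium insertion into the primary C–Br bond; the silyl ether is three carbons away and cannot be eliminated.

Step 4
Reactants: 3 7-methyl-1,4-dioxaspiro[4.5]dec-6-en-8-one; 5 [3-(tert-butyldiphenylsilyloxy)propyl]magnesium bromide; 6 allyl bromide
Product: 8 (6S,7S)-6-[3-(tert-butyldiphenylsilyloxy)propyl]-7-methyl-7-(prop-2-en-1-yl)-1,4-dioxaspiro[4.5]decan-8-one, via bromomagnesium enolate 7 (not isolated)
Conditions: CuBr·SMe2 (5 mol%), Josiphos (6 mol%, antipode chosen for the C2 configuration of 8), t-BuOMe, −78 °C, slow addition of 5; then 6 (excess), DMPU, −78 → 0 °C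
Reagents that add atoms: none
Why: Transmetalation of 5 to the chiral diphosphine–copper bromide complex (monovalent copper) gives an alkylcopper species that π-binds enone 3, adds oxidatively at the β-carbon C2 to a trivalent copper intermediate and reductively eliminates, which forms the C2–arm bond and releases bromomagnesium enolate 7; SN2 attack of the enolate carbon C1 on allyl bromide then forms the C1–chain bond. The closest known reaction type is the copper-catalysed asymmetric conjugate addition of Grignard reagents to 2-substituted cyclic enones with alkylation of the magnesium enolate in the same flask. No ring is closed. C2 is set by the ligand, which should direct the alkyl group to the Si face of the β-carbon, and C1 by the substrate, because the new C2 arm lies pseudoaxial next to the enolate methyl group (A(1,2) strain) and allyl bromide enters anti to it, giving the trans product. The step needs 1,4- over 1,2-addition, secured by the soft organocopper species and slow addition at −78 °C, and C-alkylation of one defined enolate, secured by the regiospecific enolate from the conjugate addition, the magnesium counter-ion and DMPU; the C3 ketal keeps the second carbonyl inert.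

Step 5
Reactants: 8 (6S,7S)-6-[3-(tert-butyldiphenylsilyloxy)propyl]-7-methyl-7-(prop-2-en-1-yl)-1,4-dioxaspiro[4.5]decan-8-one
Product: 9 (6S,7S,8S)-6-[3-(tert-butyldiphenylsilyloxy)propyl]-7,8-dimethyl-7-(prop-2-en-1-yl)-1,4-dioxaspiro[4.5]decan-8-ol
Conditions: MeMgBr, CeCl3, THF, −78 → 0 °C
Reagents that add atoms: methylmagnesium bromide, C[Mg]Br
Why: 1,2-Addition of the organocerium reagent, which suppresses enolisation of the hindered ketone, should occur on the face of C6 opposite to the C1 methyl group and the C2 arm (one blocks equatorial, the other axial attack on the respective chair), so the new methyl group ends up cis to the allyl chain.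

Step 6
Reactants: 9 (6S,7S,8S)-6-[3-(tert-butyldiphenylsilyloxy)propyl]-7,8-dimethyl-7-(prop-2-en-1-yl)-1,4-dioxaspiro[4.5]decan-8-ol
Product: 10 (2S,3S,4S)-2-[3-(tert-butyldiphenylsilyloxy)propyl]-4-hydroxy-3,4-dimethyl-3-(prop-2-en-1-yl)cyclohexan-1-one
Conditions: 1 M HCl, THF, 0 °C → rt, short reaction time
Reagents that add atoms: water, O
Why: Acid-catalysed ketal hydrolysis frees the C3 ketone much faster than the ketone can enolise towards C2, and the tert-butyldiphenylsilyl ether and the tertiary alcohol tolerate dilute acid.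

Step 7
Reactants: 10 (2S,3S,4S)-2-[3-(tert-butyldiphenylsilyloxy)propyl]-4-hydroxy-3,4-dimethyl-3-(prop-2-en-1-yl)cyclohexan-1-one
Product: 11 (2S,3S,4S)-2-[3-(tert-butyldiphenylsilyloxy)propyl]-3,4-dimethyl-3-(prop-2-en-1-yl)-4-(triethylsilyloxy)cyclohexan-1-one
Conditions: Et3SiOTf, 2,6-lutidine, CH2Cl2, −78 → 0 °C
Reagents that add atoms: triethylsilyl trifluoromethanesulfonate, CC[Si](CC)(CC)OS(=O)(=O)C(F)(F)F
Why: Silylation of the hindered tertiary alcohol with a silyl triflate and a hindered base protects it from Appel-type side reactions and from later lactol formation with the chain aldehyde.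

Step 8
Reactants: 11 (2S,3S,4S)-2-[3-(tert-butyldiphenylsilyloxy)propyl]-3,4-dimethyl-3-(prop-2-en-1-yl)-4-(triethylsilyloxy)cyclohexan-1-one
Product: 12 tert-butyl{3-[(1S,2S,3S)-6-(dibromomethylidene)-2,3-dimethyl-2-(prop-2-en-1-yl)-3-(triethylsilyloxy)cyclohexyl]propoxy}diphenylsilane
Conditions: CBr4, PPh3, toluene, 80 °C
Reagents that add atoms: carbon tetrabromide, BrC(Br)(Br)Br
Why: Ramirez dibromoolefination (the first stage of the Corey–Fuchs sequence) with Ph3P=CBr2 is a neutral carbonyl olefination, so the C3 ketone should be converted without epimerising C2.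

Step 9
Reactants: 12 tert-butyl{3-[(1S,2S,3S)-6-(dibromomethylidene)-2,3-dimethyl-2-(prop-2-en-1-yl)-3-(triethylsilyloxy)cyclohexyl]propoxy}diphenylsilane
Product: 13 tert-butyl{3-[(1S,2S,3S,6Z)-6-(1-bromoethylidene)-2,3-dimethyl-2-(prop-2-en-1-yl)-3-(triethylsilyloxy)cyclohexyl]propoxy}diphenylsilane
Conditions: MeZnCl (1.2 equiv), Pd(DPEphos)Cl2 (5 mol%), THF, 0 °C → rt
Reagents that add atoms: methylzinc chloride, C[Zn]Cl
Why: Negishi coupling used as the stereoselective mono-coupling of a 1,1-dibromoalkene, in which zerovalent palladium should insert into the less hindered C–Br bond (on the side of the C4 methylene, away from the substituted C2), so the methyl group ends up cis to C4.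

Step 10
Reactants: 13 tert-butyl{3-[(1S,2S,3S,6Z)-6-(1-bromoethylidene)-2,3-dimethyl-2-(prop-2-en-1-yl)-3-(triethylsilyloxy)cyclohexyl]propoxy}diphenylsilane
Product: 15 (2Z)-2-[(2R,3S,4S)-2-[3-(tert-butyldiphenylsilyloxy)propyl]-3,4-dimethyl-3-(prop-2-en-1-yl)-4-(triethylsilyloxy)cyclohexylidene]propan-1-ol, via alkenyllithium 14 (not isolated)
Conditions: t-BuLi (2.1 equiv), Et2O, −78 °C; then CH2O (gas, from cracked paraformaldehyde), −78 → 0 °C
Reagents that add atoms: tert-butyllithium, [Li]C(C)(C)C; formaldehyde, C=O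
Why: Bromine–lithium exchange proceeds with retention and the tetrasubstituted alkenyllithium is configurationally stable at −78 °C, so hydroxymethylation with formaldehyde should place the future aldehyde carbon cis to C2 (Z alkene).

Step 11
Reactants: 15 (2Z)-2-[(2R,3S,4S)-2-[3-(tert-butyldiphenylsilyloxy)propyl]-3,4-dimethyl-3-(prop-2-en-1-yl)-4-(triethylsilyloxy)cyclohexylidene]propan-1-ol
Product: 16 tert-butyldimethylsilyl ether of 15
Conditions: t-BuMe2SiCl, imidazole, DMF, rt
Reagents that add atoms: tert-butyl(chloro)dimethylsilane, CC(C)(C)[Si](C)(C)Cl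
Why: Imidazole-promoted silylation of the primary allylic alcohol masks the future enal during the chain extension.

Step 12
Reactants: 16 tert-butyldimethylsilyl ether of 15
Product: 18 3-[(1S,2R,3Z,6S)-3-[1-(tert-butyldimethylsilyloxy)propan-2-ylidene]-2-[3-(tert-butyldiphenylsilyloxy)propyl]-1,6-dimethyl-6-(triethylsilyloxy)cyclohexyl]propan-1-ol, via B-alkyl-9-BBN adduct 17 (not isolated)
Conditions: 9-BBN, THF, rt; then NaOH, H2O2, 0 °C
Reagents that add atoms: 9-borabicyclo[3.3.1]nonane, B1C2CCCC1CCC2; hydrogen peroxide, OO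
Why: Anti-Markovnikov hydroboration with 9-BBN attacks only the monosubstituted alkene (the tetrasubstituted one is inert) and oxidation of the C–B bond gives the primary alcohol.

Step 13
Reactants: 18 primary alcohol from step 12
Product: 19 3-[(1S,2R,3Z,6S)-3-[1-(tert-butyldimethylsilyloxy)propan-2-ylidene]-2-[3-(tert-butyldiphenylsilyloxy)propyl]-1,6-dimethyl-6-(triethylsilyloxy)cyclohexyl]propanal
Conditions: Dess–Martin periodinane, NaHCO3, CH2Cl2, rt
Reagents that add atoms: none
Why: Dess–Martin oxidation converts the primary alcohol to the aldehyde under buffered conditions that leave the three silyl ethers intact.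

Step 14
Reactants: 19 aldehyde from step 13
Product: 20 1,1-dibromoalkene (ring C1–CH2CH2CH=CBr2; other groups as in 19)
Conditions: CBr4, PPh3, 2,6-lutidine, CH2Cl2, 0 °C
Reagents that add atoms: carbon tetrabromide, BrC(Br)(Br)Br
Why: Ramirez dibromoolefination of an unhindered aliphatic aldehyde is fast at 0 °C, and the buffer protects the silyl ethers.

Step 15
Reactants: 21 nerol
Product: 22 [(2R,3S)-3-methyl-3-(4-methylpent-3-en-1-yl)oxiran-2-yl]methanol
Conditions: Ti(Oi-Pr)4 (cat.), D-(−)-diethyl tartrate (cat.), t-BuOOH, 4 Å molecular sieves, CH2Cl2, −20 °C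
Reagents that add atoms: tert-butyl hydroperoxide, CC(C)(C)OO
Why: Katsuki–Sharpless asymmetric epoxidation, in which the allylic hydroxyl binds the tetravalent titanium tartrate so that only the 2,3-alkene reacts, and D-(−)-tartrate should give the (2R,3S)-epoxy alcohol from this Z-allylic alcohol.

Step 16
Reactants: 22 [(2R,3S)-3-methyl-3-(4-methylpent-3-en-1-yl)oxiran-2-yl]methanol
Product: 23 (2S,3S)-3-methyl-3-(4-methylpent-3-en-1-yl)oxirane-2-carbaldehyde
Conditions: Dess–Martin periodinane, NaHCO3, CH2Cl2, 0 °C; used crude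
Reagents that add atoms: none
Why: Buffered Dess–Martin oxidation gives the epoxy aldehyde without opening the epoxide or epimerising the α-carbon (the descriptor changes only because the priorities change).

Step 17
Reactants: 23 (2S,3S)-3-methyl-3-(4-methylpent-3-en-1-yl)oxirane-2-carbaldehyde
Product: 24 (2S,3R)-3-ethenyl-2-methyl-2-(4-methylpent-3-en-1-yl)oxirane
Conditions: Ph3PCH3Br, KN(SiMe3)2, THF, 0 °C; then 23, −78 → 0 °C
Reagents that add atoms: methyltriphenylphosphonium bromide, C[P+](c1ccccc1)(c1ccccc1)c1ccccc1.[Br-]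
Why: Wittig methylenation with the non-stabilised ylide converts the aldehyde to the vinyl epoxide and leaves both epoxide stereocentres untouched.

Step 18
Reactants: 20 1,1-dibromoalkene from step 14; 24 (2S,3R)-3-ethenyl-2-methyl-2-(4-methylpent-3-en-1-yl)oxirane
Product: 26 (Z)-alkenyl bromide (ring C1–CH2CH2CH=C(Br)–CH2CH2–epoxide chain), via epoxyalkyl-9-BBN 25 (not isolated)
Conditions: 24, 9-BBN, THF, 0 °C → rt; then 20, Pd(dppf)Cl2 (cat.), AsPh3, Cs2CO3, DMF/THF/H2O, rt
Reagents that add atoms: 9-borabicyclo[3.3.1]nonane, B1C2CCCC1CCC2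
Why: 9-BBN hydroborates the vinyl group in preference to the trisubstituted alkene, and the B-alkyl Suzuki–Miyaura coupling of a 1,1-dibromoalkene should occur at the less hindered bromine trans to the existing chain, so the epoxide-bearing chain is placed trans to the ring-side chain.

Step 19
Reactants: 26 (Z)-alkenyl bromide from step 18
Product: 27 fully protected (E)-alkene (tris-silyl ether of 28)
Conditions: MeB(OH)2, Pd[P(t-Bu)3]2 (cat.), Cs2CO3, THF/H2O, 50 °C
Reagents that add atoms: methylboronic acid, CB(O)O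
Why: Suzuki–Miyaura methylation of the remaining alkenyl bromide proceeds with retention of configuration and so completes the E-trisubstituted alkene under base-only conditions that an epoxide tolerates.

Step 20
Reactants: 27 fully protected (E)-alkene
Product: 28 (2Z)-2-[(2R,3S,4S)-4-hydroxy-2-(3-hydroxypropyl)-3,4-dimethyl-3-{(3E)-4-methyl-6-[(2R,3S)-3-methyl-3-(4-methylpent-3-en-1-yl)oxiran-2-yl]hex-3-en-1-yl}cyclohexylidene]propan-1-ol
Conditions: Bu4NF, THF, rt → 40 °C
Reagents that add atoms: none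
Why: Fluoride-induced desilylation removes the triethylsilyl, tert-butyldimethylsilyl and tert-butyldiphenylsilyl ethers in one operation, and the epoxide and the alkenes are inert to fluoride.

Step 21
Reactants: 28 triol from step 20
Product: 29 (2Z)-2-[(2R,3S,4S)-4-hydroxy-2-(3-hydroxypropyl)-3,4-dimethyl-3-{(3E)-4-methyl-6-[(2R,3S)-3-methyl-3-(4-methylpent-3-en-1-yl)oxiran-2-yl]hex-3-en-1-yl}cyclohexylidene]propanal (target)
Conditions: MnO2 (activated, excess), CH2Cl2, rt
Reagents that add atoms: none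
Why: MnO2 oxidation is selective for the allylic alcohol, so the enal should form in the presence of the saturated primary and the tertiary alcohol and without Z/E isomerisation.

Compound list
1 | 1,4-dioxaspiro[4.5]dec-6-en-8-one | O=C1C=CC2(CC1)OCCO2 | starting material
2 | 7-iodo-1,4-dioxaspiro[4.5]dec-6-en-8-one | O=C1C(I)=CC2(CC1)OCCO2 | intermediate
3 | 7-methyl-1,4-dioxaspiro[4.5]dec-6-en-8-one | CC1=CC2(CCC1=O)OCCO2 | intermediate
4 | (3-bromopropoxy)(tert-butyl)diphenylsilane | CC(C)(C)[Si](OCCCBr)(c1ccccc1)c1ccccc1 | starting material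
5 | [3-(tert-butyldiphenylsilyloxy)propyl]magnesium bromide | CC(C)(C)[Si](OCCC[Mg]Br)(c1ccccc1)c1ccccc1 | intermediate
6 | allyl bromide (3-bromoprop-1-ene) | C=CCBr | starting material
7 | bromomagnesium C7=C8 enolate of (6S)-6-[3-(tert-butyldiphenylsilyloxy)propyl]-7-methyl-1,4-dioxaspiro[4.5]decan-8-one | CC1=C(O[Mg]Br)CCC2(OCCO2)[C@H]1CCCO[Si](c1ccccc1)(c1ccccc1)C(C)(C)C | intermediate
8 | (6S,7S)-6-[3-(tert-butyldiphenylsilyloxy)propyl]-7-methyl-7-(prop-2-en-1-yl)-1,4-dioxaspiro[4.5]decan-8-one | C=CC[C@@]1(C)[C@H](CCCO[Si](c3ccccc3)(c3ccccc3)C(C)(C)C)C2(CCC1=O)OCCO2 | intermediate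
9 | (6S,7S,8S)-6-[3-(tert-butyldiphenylsilyloxy)propyl]-7,8-dimethyl-7-(prop-2-en-1-yl)-1,4-dioxaspiro[4.5]decan-8-ol | C=CC[C@@]1(C)[C@H](CCCO[Si](c3ccccc3)(c3ccccc3)C(C)(C)C)C2(CC[C@]1(C)O)OCCO2 | intermediate
10 | (2S,3S,4S)-2-[3-(tert-butyldiphenylsilyloxy)propyl]-4-hydroxy-3,4-dimethyl-3-(prop-2-en-1-yl)cyclohexan-1-one | C=CC[C@@]1(C)[C@H](CCCO[Si](c3ccccc3)(c3ccccc3)C(C)(C)C)C(=O)CC[C@]1(C)O | intermediate
11 | (2S,3S,4S)-2-[3-(tert-butyldiphenylsilyloxy)propyl]-3,4-dimethyl-3-(prop-2-en-1-yl)-4-(triethylsilyloxy)cyclohexan-1-one | C=CC[C@@]1(C)[C@H](CCCO[Si](c3ccccc3)(c3ccccc3)C(C)(C)C)C(=O)CC[C@]1(C)O[Si](CC)(CC)CC | intermediate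
12 | tert-butyl{3-[(1S,2S,3S)-6-(dibromomethylidene)-2,3-dimethyl-2-(prop-2-en-1-yl)-3-(triethylsilyloxy)cyclohexyl]propoxy}diphenylsilane | C=CC[C@@]1(C)[C@H](CCCO[Si](c3ccccc3)(c3ccccc3)C(C)(C)C)C(=C(Br)Br)CC[C@]1(C)O[Si](CC)(CC)CC | intermediate
13 | tert-butyl{3-[(1S,2S,3S,6Z)-6-(1-bromoethylidene)-2,3-dimethyl-2-(prop-2-en-1-yl)-3-(triethylsilyloxy)cyclohexyl]propoxy}diphenylsilane (Br cis to C2, methyl cis to C4) | C=CC[C@@]1(C)[C@H](CCCO[Si](c3ccccc3)(c3ccccc3)C(C)(C)C)/C(=C(/C)Br)CC[C@]1(C)O[Si](CC)(CC)CC | intermediate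
14 | alkenyllithium from 13 (Li in place of Br, geometry retained) | C=CC[C@@]1(C)[C@H](CCCO[Si](c3ccccc3)(c3ccccc3)C(C)(C)C)/C(=C(/C)[Li])CC[C@]1(C)O[Si](CC)(CC)CC | intermediate
15 | (2Z)-2-[(2R,3S,4S)-2-[3-(tert-butyldiphenylsilyloxy)propyl]-3,4-dimethyl-3-(prop-2-en-1-yl)-4-(triethylsilyloxy)cyclohexylidene]propan-1-ol | C=CC[C@@]1(C)[C@H](CCCO[Si](c3ccccc3)(c3ccccc3)C(C)(C)C)/C(=C(/C)CO)CC[C@]1(C)O[Si](CC)(CC)CC | intermediate
16 | tert-butyl{[(2Z)-2-{(2R,3S,4S)-2-[3-(tert-butyldiphenylsilyloxy)propyl]-3,4-dimethyl-3-(prop-2-en-1-yl)-4-(triethylsilyloxy)cyclohexylidene}propyl]oxy}dimethylsilane | C=CC[C@@]1(C)[C@H](CCCO[Si](c3ccccc3)(c3ccccc3)C(C)(C)C)/C(=C(/C)CO[Si](C)(C)C(C)(C)C)CC[C@]1(C)O[Si](CC)(CC)CC | intermediate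
17 | B-alkyl-9-BBN adduct of 16 (boron on the terminal carbon of the former allyl group) | C(CC[C@@]1(C)[C@H](CCCO[Si](c3ccccc3)(c3ccccc3)C(C)(C)C)/C(=C(/C)CO[Si](C)(C)C(C)(C)C)CC[C@]1(C)O[Si](CC)(CC)CC)B1C2CCCC1CCC2 | intermediate
18 | 3-[(1S,2R,3Z,6S)-3-[1-(tert-butyldimethylsilyloxy)propan-2-ylidene]-2-[3-(tert-butyldiphenylsilyloxy)propyl]-1,6-dimethyl-6-(triethylsilyloxy)cyclohexyl]propan-1-ol | OCCC[C@@]1(C)[C@H](CCCO[Si](c3ccccc3)(c3ccccc3)C(C)(C)C)/C(=C(/C)CO[Si](C)(C)C(C)(C)C)CC[C@]1(C)O[Si](CC)(CC)CC | intermediate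
19 | 3-[(1S,2R,3Z,6S)-3-[1-(tert-butyldimethylsilyloxy)propan-2-ylidene]-2-[3-(tert-butyldiphenylsilyloxy)propyl]-1,6-dimethyl-6-(triethylsilyloxy)cyclohexyl]propanal | O=CCC[C@@]1(C)[C@H](CCCO[Si](c3ccccc3)(c3ccccc3)C(C)(C)C)/C(=C(/C)CO[Si](C)(C)C(C)(C)C)CC[C@]1(C)O[Si](CC)(CC)CC | intermediate
20 | 1,1-dibromoalkene: 19 with CHO replaced by CH=CBr2 (4,4-dibromobut-3-en-1-yl chain on C1) | BrC(Br)=CCC[C@@]1(C)[C@H](CCCO[Si](c3ccccc3)(c3ccccc3)C(C)(C)C)/C(=C(/C)CO[Si](C)(C)C(C)(C)C)CC[C@]1(C)O[Si](CC)(CC)CC | intermediate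
21 | nerol, (2Z)-3,7-dimethylocta-2,6-dien-1-ol | CC(C)=CCC/C(C)=C\CO | starting material
22 | [(2R,3S)-3-methyl-3-(4-methylpent-3-en-1-yl)oxiran-2-yl]methanol | CC(C)=CCC[C@]1(C)O[C@@H]1CO | intermediate
23 | (2S,3S)-3-methyl-3-(4-methylpent-3-en-1-yl)oxirane-2-carbaldehyde | CC(C)=CCC[C@]1(C)O[C@@H]1C=O | intermediate
24 | (2S,3R)-3-ethenyl-2-methyl-2-(4-methylpent-3-en-1-yl)oxirane | CC(C)=CCC[C@]1(C)O[C@@H]1C=C | intermediate
25 | 9-{2-[(2R,3S)-3-methyl-3-(4-methylpent-3-en-1-yl)oxiran-2-yl]ethyl}-9-borabicyclo[3.3.1]nonane | CC(C)=CCC[C@]1(C)O[C@@H]1CCB1C2CCCC1CCC2 | intermediate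
26 | (Z)-alkenyl bromide: ring C1–CH2CH2–CH=C(Br)–CH2CH2–[(2R,3S)-epoxide], epoxide chain trans to the ring-side chain; silyl ethers as in 20 | CC(C)=CCC[C@]1(C)O[C@@H]1CC/C(Br)=C/CC[C@@]1(C)[C@H](CCCO[Si](c3ccccc3)(c3ccccc3)C(C)(C)C)/C(=C(/C)CO[Si](C)(C)C(C)(C)C)CC[C@]1(C)O[Si](CC)(CC)CC | intermediate
27 | tris-silyl ether of 28 (C6–O triethylsilyl, allylic O tert-butyldimethylsilyl, arm O tert-butyldiphenylsilyl; chain alkene E) | CC(C)=CCC[C@]1(C)O[C@@H]1CC/C(C)=C/CC[C@@]1(C)[C@H](CCCO[Si](c3ccccc3)(c3ccccc3)C(C)(C)C)/C(=C(/C)CO[Si](C)(C)C(C)(C)C)CC[C@]1(C)O[Si](CC)(CC)CC | intermediate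
28 | (2Z)-2-[(2R,3S,4S)-4-hydroxy-2-(3-hydroxypropyl)-3,4-dimethyl-3-{(3E)-4-methyl-6-[(2R,3S)-3-methyl-3-(4-methylpent-3-en-1-yl)oxiran-2-yl]hex-3-en-1-yl}cyclohexylidene]propan-1-ol | CC(C)=CCC[C@]1(C)O[C@@H]1CC/C(C)=C/CC[C@@]1(C)[C@H](CCCO)/C(=C(/C)CO)CC[C@]1(C)O | intermediate
29 | (2Z)-2-[(2R,3S,4S)-4-hydroxy-2-(3-hydroxypropyl)-3,4-dimethyl-3-{(3E)-4-methyl-6-[(2R,3S)-3-methyl-3-(4-methylpent-3-en-1-yl)oxiran-2-yl]hex-3-en-1-yl}cyclohexylidene]propanal | CC(C)=CCC[C@]1(C)O[C@@H]1CC/C(C)=C/CC[C@@]1(C)[C@H](CCCO)/C(=C(/C)C=O)CC[C@]1(C)O | target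

Total step count: 21 (steps 1–21, Grignard formation included).
Longest linear sequence: 17 steps (steps 1, 2, 4–14, 18–21).

Steps most likely to fail

Step 4. The conjugate addition may be slow at a β-carbon flanked by the ketal carbon, and the tetrasubstituted magnesium enolate may be allylated incompletely or on oxygen. The fallback sets out from 3 and 5 and separates the two bond formations. The same copper-catalysed addition is run with Me3SiCl, which also accelerates the addition, so that the enolate is captured as the trimethylsilyl enol ether F1. MeLi cleaves F1 to the lithium enolate, which allyl chloroformate acylates on oxygen to the allyl enol carbonate F2. Pd(PPh3)4 (zerovalent palladium) then brings about the decarboxylative Tsuji allylation at C1, again anti to the C2 arm, and the route is rejoined at 8.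

Step 18. The vinyl epoxide may be opened reductively during hydroboration, the γ-epoxy alkylborate may undergo 1,3-elimination under the basic coupling conditions, and the trans selectivity of the coupling may be incomplete. The fallback sets out from aldehyde 19 and epoxy alcohol 22 and replaces the cross-coupling by sulfone alkylation. Wittig reaction of 19 with Ph3P=C(CH3)CO2Et should give the E-enoate F3, i-Bu2AlH reduction the allylic alcohol F4, CBr4/PPh3 the allylic bromide F5 and PhSO2Na the allylic sulfone F6. In parallel 22 is converted with I2, PPh3 and imidazole into the epoxy iodide F7. The lithium anion of F6 (n-BuLi, THF, −78 °C) is alkylated by F7 to the sulfone F8, and reductive desulfonylation with LiBHEt3 and Pd(dppp)Cl2 (cat.) leads to 27, where the route is rejoined. This fallback carries a risk of its own: the π-allyl intermediate has two secondary termini, so hydride delivery may also give the transposed alkene.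

Step 9. The two geminal C–Br bonds may not be discriminated well enough in the oxidative addition, which would give an isomer mixture or double methylation; the same fallback also bypasses a sluggish dibromoolefination of the hindered ketone in step 8. The fallback sets out from ketone 11. CeCl3-mediated addition of isopropenylmagnesium bromide gives the tertiary allylic alcohol F9. Oxidative 1,3-transposition with pyridinium chlorochromate, (C5H5NH)[CrO3Cl] (Babler–Dauben oxidation), gives the enal F10; its isomer with the methyl group on the side of the C4 methylene should be the less strained one and can be enriched by equilibration with a trace of iodine. Luche reduction (NaBH4, CeCl3·7H2O) of F10 returns to 15.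

Further compounds
F1 | step 4 | trimethylsilyl enol ether of (6S)-6-[3-(tert-butyldiphenylsilyloxy)propyl]-7-methyl-1,4-dioxaspiro[4.5]decan-8-one (C7=C8) | CC1=C(O[Si](C)(C)C)CCC2(OCCO2)[C@H]1CCCO[Si](c1ccccc1)(c1ccccc1)C(C)(C)C
F2 | step 4 | allyl enol carbonate of the same ketone (C7=C8) | CC1=C(OC(=O)OCC=C)CCC2(OCCO2)[C@H]1CCCO[Si](c1ccccc1)(c1ccccc1)C(C)(C)C
F3 | step 18 | ethyl (2E)-2-methylpent-2-enoate carrying the ring of 19 at C5 | CCOC(=O)/C(C)=C/CC[C@@]1(C)[C@H](CCCO[Si](c3ccccc3)(c3ccccc3)C(C)(C)C)/C(=C(/C)CO[Si](C)(C)C(C)(C)C)CC[C@]1(C)O[Si](CC)(CC)CC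
F4 | step 18 | (2E)-allylic alcohol from F3 | OC/C(C)=C/CC[C@@]1(C)[C@H](CCCO[Si](c3ccccc3)(c3ccccc3)C(C)(C)C)/C(=C(/C)CO[Si](C)(C)C(C)(C)C)CC[C@]1(C)O[Si](CC)(CC)CC
F5 | step 18 | (2E)-allylic bromide from F4 | BrC/C(C)=C/CC[C@@]1(C)[C@H](CCCO[Si](c3ccccc3)(c3ccccc3)C(C)(C)C)/C(=C(/C)CO[Si](C)(C)C(C)(C)C)CC[C@]1(C)O[Si](CC)(CC)CC
F6 | step 18 | (2E)-allylic phenyl sulfone from F5 | O=S(=O)(c4ccccc4)C/C(C)=C/CC[C@@]1(C)[C@H](CCCO[Si](c3ccccc3)(c3ccccc3)C(C)(C)C)/C(=C(/C)CO[Si](C)(C)C(C)(C)C)CC[C@]1(C)O[Si](CC)(CC)CC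
F7 | step 18 | (2S,3S)-2-(iodomethyl)-3-methyl-3-(4-methylpent-3-en-1-yl)oxirane | CC(C)=CCC[C@]1(C)O[C@@H]1CI
F8 | step 18 | alkylated sulfone (27 with a phenylsulfonyl group on the allylic CH next to the chain C-methyl carbon; mixture at that carbon) | CC(C)=CCC[C@]1(C)O[C@@H]1CC(S(=O)(=O)c4ccccc4)/C(C)=C/CC[C@@]1(C)[C@H](CCCO[Si](c3ccccc3)(c3ccccc3)C(C)(C)C)/C(=C(/C)CO[Si](C)(C)C(C)(C)C)CC[C@]1(C)O[Si](CC)(CC)CC
F9 | step 9 | tertiary allylic alcohol from 11 (isopropenyl and hydroxyl on C3; configuration at C3 not controlled) | C=CC[C@@]1(C)[C@H](CCCO[Si](c3ccccc3)(c3ccccc3)C(C)(C)C)C(O)(C(C)=C)CC[C@]1(C)O[Si](CC)(CC)CC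
F10 | step 9 | (2Z)-2-[(2R,3S,4S)-2-[3-(tert-butyldiphenylsilyloxy)propyl]-3,4-dimethyl-3-(prop-2-en-1-yl)-4-(triethylsilyloxy)cyclohexylidene]propanal | C=CC[C@@]1(C)[C@H](CCCO[Si](c3ccccc3)(c3ccccc3)C(C)(C)C)/C(=C(/C)C=O)CC[C@]1(C)O[Si](CC)(CC)CC
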